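**Plan**

- Retrosynthesis: cut the aryl–C11 bond (B-alkyl Suzuki) and C9=C11 (methylenation) to reach a bicyclic C9 enone. Then cut C7=C8 and C5–C10 together, which opens both rings to the acyclic keto-enal 8. The chain is cut at C1–C10, C5=C6 and C3–C4.
- Enabling feature (drimane numbering): C9 lies between C8 and C10, the two carbons that must bond to C7 and C5. As a ketone, C9 makes C8/C10 a 1,3-bis-nucleophile; C5–C6–C7 as an (E)-enal is the matching 1,3-bis-electrophile. The C1–C3 tether and the quaternary C4 (gem-dimethyl, no γ-hydrogen) steer the event into ring A and then ring B.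
- Forward: the chain is joined from isobutyronitrile, 1,3-dibromopropane, 3-pentanone and a formylmethylene ylide. Ring A and then ring B close in step 6. The C9 carbonyl is then converted into the exocyclic C9=C11 methylene, which is hydroborated and coupled to the arene; the MOM groups come off last.
- Stereochemistry: C5 from the chiral amine catalyst (face shielding of the iminium ion); C10 relative to C5 through a chair transition state (trans ring fusion); C9 from α-face hydroboration opposite the axial C10 methyl.

Key step: step 6

Remark: drimane numbering (C1–C10 decalin carbons, C11 the benzylic CH2 on C9, C12 the methyl on C8) is used for all intermediates; methyl 3-bromo-4,5-dihydroxybenzoate and the other numbered starting materials are taken as commercially available.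

**Step 1**
Reactants: 1 isobutyronitrile; 2 1,3-dibromopropane
Product: 3 5-bromo-2,2-dimethylpentanenitrile
Conditions: LiN(i-Pr)2, THF, −78 °C; then 2 (3 equiv), −78 → 23 °C
Reagents that add atoms: none
Why: SN2 alkylation of the lithiated nitrile builds the quaternary C4 and the C3–C4 bond, and the excess dibromide should suppress double alkylation (nitrile anion alkylation).

**Step 2**
Reactants: 4 3-pentanone; 3 5-bromo-2,2-dimethylpentanenitrile
Product: 5 2,2,6-trimethyl-7-oxononanenitrile (racemic)
Conditions: 4 (3 equiv), LiN(i-Pr)2, THF, −78 °C; then 3, DMPU, −78 → 23 °C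
Reagents that add atoms: none
Why: Enolate alkylation of the symmetrical ketone (used in excess) with the primary bromide forms C1–C10 without a regiochemical issue, the hindered tertiary nitrile should be inert, and the new centre need not be controlled because it is enolised again in step 6.

**Step 3**
Reactants: 5 2,2,6-trimethyl-7-oxononanenitrile
Product: 6 7-hydroxy-2,2,6-trimethylnonanal (mixture of diastereomers)
Conditions: i-Bu2AlH (2.5 equiv), CH2Cl2, −78 → 0 °C; then 1 M aq. HCl
Reagents that add atoms: water, O
Why: i-Bu2AlH reduction stops at the aldimine for the nitrile (hydrolysed to the C5 aldehyde on work-up) and reduces the ketone to the alcohol, which masks C9 during chain extension (nitrile-to-aldehyde reduction).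

**Step 4**
Reactants: 6 7-hydroxy-2,2,6-trimethylnonanal
Product: 7 (E)-9-hydroxy-4,4,8-trimethylundec-2-enal (mixture of diastereomers)
Conditions: Ph3P=CHCHO (1.5 equiv), toluene, 90 °C
Reagents that add atoms: (triphenylphosphoranylidene)acetaldehyde, O=CC=P(c1ccccc1)(c1ccccc1)c1ccccc1
Why: Wittig olefination with the stabilised formylmethylene ylide should give the (E)-enal (C5=C6, C7), and the neopentyl product enal is too hindered to be homologated a second time.

**Step 5**
Reactants: 7 (E)-9-hydroxy-4,4,8-trimethylundec-2-enal
Product: 8 (E)-4,4,8-trimethyl-9-oxoundec-2-enal (racemic at the enolisable C10)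
Conditions: Dess–Martin periodinane, NaHCO3, CH2Cl2, 0 → 23 °C
Reagents that add atoms: none
Why: Dess–Martin oxidation returns the C9 ketone under buffered, non-basic conditions, so the enal survives and no premature racemic cyclisation is expected.

**Step 6**
Reactants: 8 (E)-4,4,8-trimethyl-9-oxoundec-2-enal
Product: 10 (4aS,8aS)-2,5,5,8a-tetramethyl-4a,5,6,7,8,8a-hexahydronaphthalen-1(4H)-one, via keto-aldehyde Michael adduct 9 (not isolated)
Conditions: (S)-2-[diphenyl(trimethylsilyloxy)methyl]pyrrolidine (20 mol %), PhCO2H (20 mol %), toluene, 23 → 50 °C, one flask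
Reagents that add atoms: none
Why: Proposed new method: the (S)-amine condenses with the enal of 8 to an (E)-iminium ion, the more substituted C9=C10 enol of the ketone adds to C5 in a 6-(enolexo)-exo-trig Michael reaction that closes ring A and forms C5–C10, and the same amine then converts the freed C7 aldehyde of 9 into an iminium ion that is attacked by the C8 enol (6-(enolendo)-exo-trig Mannich-type aldol) and eliminated to the C7=C8 enone, closing ring B. The closest known reaction type is the secondary-amine-catalysed Michael/aldol-condensation cascade of β-keto esters with enals to cyclohexenones; new here is an unactivated, α-branched ketone as the intramolecular donor. C5 is set by the catalyst, whose diphenyl(silyloxy)methyl group shields one face of the s-trans iminium ion so that C10 adds to the open face, which for the (S)-catalyst should give 5S. C10 is set relative to C5 in a chair-like transition state with the iminium-bearing C6 arm and the bulky tetrasubstituted enol unit at C9 both pseudo-equatorial and the C10 methyl axial, which becomes the trans ring fusion once ring B closes. The selectivities needed are C10 over C8 as Michael donor (secured by ring size, since C8 could only close an eight-membered ring), iminium instead of dienamine activation (secured by the quaternary C4, which leaves the enal without γ-hydrogens) and aldol closure of C8 onto C7 (the alternative C6-to-C9 closure would give a cyclobutanol). Dehydration should make the cascade irreversible, and both enantiomers of 8 converge because C10 passes through the enol.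

**Step 7**
Reactants: 10 (4aS,8aS)-2,5,5,8a-tetramethyl-4a,5,6,7,8,8a-hexahydronaphthalen-1(4H)-one
Product: 11 (4aS,8aS)-2,5,5,8a-tetramethyl-1-methylidene-1,4,4a,5,6,7,8,8a-octahydronaphthalene (drima-7,9(11)-diene)
Conditions: Ph3PCH3Br, KOt-Bu, toluene, 90 °C
Reagents that add atoms: methyltriphenylphosphonium bromide, C[P+](c1ccccc1)(c1ccccc1)c1ccccc1.[Br-]
Why: Wittig methylenation under forcing conditions used for hindered ketones converts the C9 carbonyl into C9=C11; C10 is quaternary and C5 is not acidic, so no stereocentre is at risk.

**Step 8**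
Reactants: 12 methyl 3-bromo-4,5-dihydroxybenzoate
Product: 13 methyl 3-bromo-4,5-bis(methoxymethoxy)benzoate
Conditions: MOMCl (3 equiv), i-Pr2NEt, CH2Cl2, 0 → 23 °C
Reagents that add atoms: chloromethyl methyl ether, COCCl
Why: O-alkylation of both phenols gives MOM acetals that are small enough next to the bromide for the coupling and stable to aqueous base (acetal protection of a catechol).

**Step 9**
Reactants: 11 drima-7,9(11)-diene; 14 9-borabicyclo[3.3.1]nonane (9-BBN); 13 methyl 3-bromo-4,5-bis(methoxymethoxy)benzoate
Product: 16 methyl 3,4-bis(methoxymethoxy)-5-{[(1S,4aS,8aS)-2,5,5,8a-tetramethyl-1,4,4a,5,6,7,8,8a-octahydronaphthalen-1-yl]methyl}benzoate, via B-alkyl-9-BBN adduct 15 (not isolated)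
Conditions: 14, THF, 0 → 60 °C; then 13, Pd(dppf)Cl2·CH2Cl2 (5 mol %), 3 M aq. K3PO4, DMF, 50 °C
Reagents that add atoms: none
Why: 9-BBN should add only to the exocyclic C9=C11 terminus and from the α-face, opposite the axial C10 methyl, placing boron on C11 and hydrogen on C9 (9α-H, 9S); the primary alkylborane then undergoes B-alkyl Suzuki–Miyaura coupling with 13, while the trisubstituted ring alkene, the ester and the MOM ethers should be untouched.

**Step 10**
Reactants: 16 methyl 3,4-bis(methoxymethoxy)-5-{[(1S,4aS,8aS)-2,5,5,8a-tetramethyl-1,4,4a,5,6,7,8,8a-octahydronaphthalen-1-yl]methyl}benzoate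
Product: 17 methyl 3,4-dihydroxy-5-{[(1S,4aS,8aS)-2,5,5,8a-tetramethyl-1,4,4a,5,6,7,8,8a-octahydronaphthalen-1-yl]methyl}benzoate (target)
Conditions: Me3SiOTf, 2,2′-bipyridyl, MeCN, 0 → 23 °C; then H2O
Reagents that add atoms: none
Why: Silyl triflate/bipyridyl cleavage of aryl MOM ethers goes through the aryl silyl ethers, which hydrolyse on adding water; it avoids free protic acid, which could shift the C7=C8 alkene or add the phenol ortho to C11 across it to form a chroman.

**Compound list**

1 | isobutyronitrile | CC(C)C#N | starting material
2 | 1,3-dibromopropane | BrCCCBr | starting material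
3 | 5-bromo-2,2-dimethylpentanenitrile | CC(C)(CCCBr)C#N | intermediate
4 | 3-pentanone | CCC(=O)CC | starting material
5 | 2,2,6-trimethyl-7-oxononanenitrile (racemic) | CCC(=O)C(C)CCCC(C)(C)C#N | intermediate
6 | 7-hydroxy-2,2,6-trimethylnonanal (diastereomer mixture) | CCC(O)C(C)CCCC(C)(C)C=O | intermediate
7 | (E)-9-hydroxy-4,4,8-trimethylundec-2-enal (diastereomer mixture) | CCC(O)C(C)CCCC(C)(C)/C=C/C=O | intermediate
8 | (E)-4,4,8-trimethyl-9-oxoundec-2-enal (racemic) | CCC(=O)C(C)CCCC(C)(C)/C=C/C=O | intermediate
9 | 2-[(1S,2S)-2,6,6-trimethyl-2-propanoylcyclohexyl]acetaldehyde (not isolated) | CCC(=O)[C@@]1(C)CCCC(C)(C)[C@@H]1CC=O | intermediate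
10 | (4aS,8aS)-2,5,5,8a-tetramethyl-4a,5,6,7,8,8a-hexahydronaphthalen-1(4H)-one | O=C1C(C)=CC[C@H]2C(C)(C)CCC[C@]12C | intermediate
11 | (4aS,8aS)-2,5,5,8a-tetramethyl-1-methylidene-1,4,4a,5,6,7,8,8a-octahydronaphthalene | C=C1C(C)=CC[C@H]2C(C)(C)CCC[C@]12C | intermediate
12 | methyl 3-bromo-4,5-dihydroxybenzoate | COC(=O)c1cc(O)c(O)c(Br)c1 | starting material
13 | methyl 3-bromo-4,5-bis(methoxymethoxy)benzoate | COCOc1cc(C(=O)OC)cc(Br)c1OCOC | intermediate
14 | 9-borabicyclo[3.3.1]nonane (9-BBN) | B1C2CCCC1CCC2 | starting material
15 | 9-{[(1S,4aS,8aR)-2,5,5,8a-tetramethyl-1,4,4a,5,6,7,8,8a-octahydronaphthalen-1-yl]methyl}-9-borabicyclo[3.3.1]nonane (not isolated) | C(B3C4CCCC3CCC4)[C@H]1C(C)=CC[C@H]2C(C)(C)CCC[C@]12C | intermediate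
16 | methyl 3,4-bis(methoxymethoxy)-5-{[(1S,4aS,8aS)-2,5,5,8a-tetramethyl-1,4,4a,5,6,7,8,8a-octahydronaphthalen-1-yl]methyl}benzoate | COCOc1cc(C(=O)OC)cc(C[C@H]2C(C)=CC[C@H]3C(C)(C)CCC[C@]23C)c1OCOC | intermediate
17 | methyl 3,4-dihydroxy-5-{[(1S,4aS,8aS)-2,5,5,8a-tetramethyl-1,4,4a,5,6,7,8,8a-octahydronaphthalen-1-yl]methyl}benzoate | COC(=O)c1cc(O)c(O)c(C[C@H]2C(C)=CC[C@H]3C(C)(C)CCC[C@]23C)c1 | target

**Totals**

Total step count: 10. Longest linear sequence: 9 steps (steps 1–7, 9 and 10).

**Steps most likely to fail**

1. Step 6 (Proposed new method). The unactivated ketone enol may not add to the hindered β-tert-alkyl iminium ion, or facial control at C5 and the cis/trans ratio at the ring fusion may be poor. Fallback: the cascade is run from 8 under anionic, thermodynamic conditions (KOt-Bu, t-BuOH/THF, 23 → 50 °C; base-mediated intramolecular Michael addition and aldol condensation, known chemistry). This should give the racemic trans-enone through racemic 9, that is, 9 and 10 together with their mirror images ent-9 F1 and ent-10 F2. The racemate is resolved by preparative chromatography on a chiral stationary phase (amylose tris(3,5-dimethylphenylcarbamate), supercritical CO2/MeOH). Enantiopure 10 re-enters the route at step 7.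

2. Step 9. Boron-to-palladium transfer from the hindered, β-branched alkylborane may be too slow, so that protodeboronation of 15 and debromination of 13 take over. Fallback: 15 is oxidised in the same flask (NaOH, H2O2) to drimenol F3, which is converted into 11-bromodrim-7-ene F4 (CBr4, PPh3, CH2Cl2). F4 is joined to 13 by nickel-catalysed reductive cross-electrophile coupling (NiI2, 4,4′-di-tert-butyl-2,2′-bipyridine, Zn, NaI, DMA, 60 °C), a known aryl bromide/alkyl bromide coupling that needs no organoboron transfer. This gives 16, and the route continues with step 10.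

3. Step 7. The ylide may act as a base on the doubly flanked C9 carbonyl (γ-deprotonation, leading to recovered or deconjugated enone) instead of adding to it. Fallback: 10 is treated with MeLi (THF, −78 °C; 1,2-addition) to give the tertiary allylic alcohol (4aS,8aS)-1,2,5,5,8a-pentamethyl-1,4,4a,5,6,7,8,8a-octahydronaphthalen-1-ol F5 (either C9 epimer). F5 is dehydrated with the Burgess reagent (benzene, 50 °C); only C11 carries a hydrogen that can be lost next to C9, so 11 should result, and the route continues with step 9.

**Further compounds**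

F1 | step 6 | 2-[(1R,2R)-2,6,6-trimethyl-2-propanoylcyclohexyl]acetaldehyde (ent-9) | CCC(=O)[C@]1(C)CCCC(C)(C)[C@H]1CC=O
F2 | step 6 | (4aR,8aR)-2,5,5,8a-tetramethyl-4a,5,6,7,8,8a-hexahydronaphthalen-1(4H)-one (ent-10) | O=C1C(C)=CC[C@@H]2C(C)(C)CCC[C@@]12C
F3 | step 9 | [(1S,4aS,8aS)-2,5,5,8a-tetramethyl-1,4,4a,5,6,7,8,8a-octahydronaphthalen-1-yl]methanol (drimenol) | OC[C@H]1C(C)=CC[C@H]2C(C)(C)CCC[C@]12C
F4 | step 9 | (1S,4aS,8aS)-1-(bromomethyl)-2,5,5,8a-tetramethyl-1,4,4a,5,6,7,8,8a-octahydronaphthalene | BrC[C@H]1C(C)=CC[C@H]2C(C)(C)CCC[C@]12C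
F5 | step 7 | (4aS,8aS)-1,2,5,5,8a-pentamethyl-1,4,4a,5,6,7,8,8a-octahydronaphthalen-1-ol | OC1(C)C(C)=CC[C@H]2C(C)(C)CCC[C@]12C
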